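**Plan**
- Retrosynthesis cuts, in order: the C2–Cl bond (chloride opening of a C1–C2 oxirane), the oxirane C2–O bond (dehydrative closure of a trans C1,C2-diol), the C2–O and C5–O bonds together (singlet oxygen across the C2–C5 diene), the benzoate C–O bonds at O6 and O7, and last the C1–O and C6–O bonds (dioxygenase on benzoic acid).
- Forward: the six-membered ring is the benzene ring of benzoic acid and no carbocycle is built. Only heterocycles are closed: a 1,3-dioxolane orthobenzoate on O1/O6 (the later O6 benzoate), a 2,3-dioxabicyclo[2.2.2]octene peroxide, then an oxirane, each opened again.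
- Enabling feature: C1 (carbinol carbon carrying C7) and C6 bear cis oxygens and are the ipso and ortho carbons of a benzoate ring; C2–C5 remain as a diene in that ring.
- Stereochemistry: C1 and C6 come from the enzyme. C2 and C5 come from suprafacial O2 addition anti to the cis-fused orthoester. C2 is then inverted twice (oxirane closure, chloride opening); C5 is not touched.

Key step: step 1

Remark: the target's numbering (C1 quaternary carbinol, C2–C5 former diene, C6 second carbinol, C7 exocyclic carbon; O1, O2, O5, O6, O7 on them) is used for every intermediate, and orthobenzoates 5, 6, 8 and 9 are carried as both epimers at the orthoester carbon, assumed not to affect the facial selectivity of step 6.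

**Step 1**
Reactants: 1 benzoic acid (fed as sodium benzoate)
Product: 2 (1S,2R)-1,2-dihydroxycyclohexa-3,5-diene-1-carboxylic acid
Conditions: Cupriavidus necator B9 whole cells (benzoate 1,2-dioxygenase induced, cis-diol dehydrogenase absent), fructose, air, phosphate buffer pH 7, 30 °C; broth to pH 3, EtOAc extraction
Reagents that add atoms: dioxygen, O=O
Why: The Rieske [2Fe–2S] cluster of the oxygenase relays two electrons from NADH to a mononuclear non-heme iron centre resting in the divalent state, where O2 is activated and both oxygen atoms are delivered to one face of the ipso carbon C1 and the ortho carbon C6, forming the C1–O and C6–O bonds. The closest known reaction type is Rieske arene cis-dihydroxylation as shown by toluene dioxygenase, and benzoate is this enzyme's native substrate. No ring is closed; the aromatic ring is only dearomatised to a cyclohexadiene. Both new stereocentres (C1 S, C6 R) are set by the active site, which anchors the carboxylate and exposes one ortho position and one ring face to the iron-bound oxygen. The step needs ipso,ortho regioselectivity, cis delivery, one enantiomer and no further oxidation; the first three are properties of the enzyme, and the last is secured by the missing dehydrogenase, so the diol accumulates instead of going on to catechol.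

**Step 2**
Reactants: 2 (1S,2R)-1,2-dihydroxycyclohexa-3,5-diene-1-carboxylic acid
Product: 3 methyl (1S,2R)-1,2-dihydroxycyclohexa-3,5-diene-1-carboxylate
Conditions: MeI, KHCO3, DMF, rt
Reagents that add atoms: iodomethane, CI
Why: Carboxylate O-alkylation (SN2 on iodomethane) under bicarbonate buffering esterifies the acid without the strong acid that would dehydrate and rearomatise the dienediol, and no stereocentre is touched.

**Step 3**
Reactants: 3 methyl (1S,2R)-1,2-dihydroxycyclohexa-3,5-diene-1-carboxylate; 4 trimethyl orthobenzoate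
Product: 5 methyl (3aS,7aR)-2-methoxy-2-phenyl-3a,7a-dihydro-1,3-benzodioxole-3a-carboxylate (cyclic orthobenzoate on O1/O6)
Conditions: PhC(OMe)3, PPTS (cat.), CH2Cl2, 0 °C to rt; Et3N quench
Reagents that add atoms: trimethyl orthobenzoate (4), COC(OC)(OC)c1ccccc1
Why: Acid-catalysed transorthoesterification onto the cis-1,2-diol closes a cis-fused 2-methoxy-2-phenyl-1,3-dioxolane that blocks the O1/O6 face and already carries the future O6 benzoyl group; the new orthoester centre forms as both epimers, which does not matter because it is destroyed in step 7.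

**Step 4**
Reactants: 5 cyclic orthobenzoate methyl ester
Product: 6 [(3aR,7aR)-2-methoxy-2-phenyl-3a,7a-dihydro-1,3-benzodioxol-3a-yl]methanol
Conditions: LiAlH4, THF, 0 °C; H2O then aq NaOH work-up
Reagents that add atoms: none
Why: Hydride reduction of the ester to the primary C7 alcohol, to which orthoesters and unactivated dienes are inert, with an alkaline work-up that keeps the orthoester intact.

**Step 5**
Reactants: 6 orthoester alcohol; 7 benzoyl chloride
Product: 8 [(3aR,7aR)-2-methoxy-2-phenyl-3a,7a-dihydro-1,3-benzodioxol-3a-yl]methyl benzoate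
Conditions: BzCl, pyridine, DMAP (cat.), CH2Cl2, 0 °C
Reagents that add atoms: benzoyl chloride (7), O=C(Cl)c1ccccc1
Why: DMAP-catalysed O-acylation (nucleophilic acyl substitution) at the only free hydroxyl, under basic conditions that spare the orthoester.

**Step 6**
Reactants: 8 orthoester diene benzoate
Product: 9 2,5-epidioxide of 8 (C2–O–O–C5 bridge on the face opposite the dioxolane; C1 R, C2 R, C5 S, C6 R)
Conditions: O2, tetraphenylporphyrin (cat.), visible light, CH2Cl2, −20 °C
Reagents that add atoms: dioxygen, O=O
Why: The [4+2] cycloaddition of singlet oxygen to the cyclohexa-1,3-diene is suprafacial, so O2 and O5 arrive cis to each other, and it should occur on the face opposite the cis-fused dioxolane and its endo substituent, setting C2 and C5 with both new oxygens anti to O1 and O6.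

**Step 7**
Reactants: 9 orthoester endoperoxide
Product: 10 [(1R,2R,5S,6R)-6-benzoyloxy-1-hydroxy-2,5-epidioxycyclohex-3-en-1-yl]methyl benzoate
Conditions: AcOH/H2O/THF (3:1:1), 0 °C to rt
Reagents that add atoms: water, O
Why: Mild acid hydrolysis of the cyclic orthoester (hemiorthoester collapse) should leave the benzoate on the secondary O6, the more stable isomer to which any tertiary O1 benzoate converges by acid-catalysed 1,2-acyl shift across the cis-diol; no other hydroxyl is present to take the acyl group and the dialkyl peroxide bridge tolerates dilute acetic acid.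

**Step 8**
Reactants: 10 hydroxy dibenzoate endoperoxide
Product: 11 [(1S,2R,5S,6R)-6-benzoyloxy-1,2,5-trihydroxycyclohex-3-en-1-yl]methyl benzoate
Conditions: thiourea (2.2 equiv), MeOH, rt
Reagents that add atoms: none
Why: Thiourea reduction cleaves only the O–O bond of the endoperoxide, so both C–O bonds and the configurations at C2 and C5 are kept, and the neutral medium avoids benzoyl migration and base-induced Kornblum–DeLaMare rearrangement.

**Step 9**
Reactants: 11 triol dibenzoate
Product: 12 [(1S,2S,5S,6R)-6-benzoyloxy-1,2-epoxy-5-hydroxycyclohex-3-en-1-yl]methyl benzoate (oxirane oxygen on the face of O6)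
Conditions: PPh3, DIAD, THF, 0 °C to rt
Reagents that add atoms: none
Why: Mitsunobu cyclodehydration of the trans-1,2-diol turns the secondary allylic O2 into an oxyphosphonium leaving group that the anti-disposed tertiary O1 displaces with inversion at C2, while oxyphosphonium formation at O5 is reversible and has no hydroxyl neighbour to close onto, as in the known selective epoxide formation from cyclohexene triols.

**Step 10**
Reactants: 12 oxirane
Product: 13 [(1R,2R,5S,6R)-6-benzoyloxy-2-chloro-1,5-dihydroxycyclohex-3-en-1-yl]methyl benzoate (CNP0326102.1)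
Conditions: LiCl, AcOH, THF, 0 °C to rt
Reagents that add atoms: lithium chloride, [Li+].[Cl-]
Why: Acid-assisted SN2 opening of the vinyl epoxide by chloride at C2, which is both the allylic and the less substituted oxirane carbon, proceeds with inversion, so chlorine ends trans to the C1 hydroxyl and cis to O5 (C2 R), with overall retention relative to triol 11.

**Compound list**
1 | benzoic acid | OC(=O)c1ccccc1 | starting material
2 | (1S,2R)-1,2-dihydroxycyclohexa-3,5-diene-1-carboxylic acid | OC(=O)[C@]1(O)C=CC=C[C@H]1O | intermediate
3 | methyl (1S,2R)-1,2-dihydroxycyclohexa-3,5-diene-1-carboxylate | COC(=O)[C@]1(O)C=CC=C[C@H]1O | intermediate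
4 | trimethyl orthobenzoate | COC(OC)(OC)c1ccccc1 | starting material
5 | methyl (3aS,7aR)-2-methoxy-2-phenyl-3a,7a-dihydro-1,3-benzodioxole-3a-carboxylate, both epimers at the orthoester carbon | COC(=O)[C@]1(OC2(OC)c3ccccc3)C=CC=C[C@H]1O2 | intermediate
6 | [(3aR,7aR)-2-methoxy-2-phenyl-3a,7a-dihydro-1,3-benzodioxol-3a-yl]methanol | OC[C@]1(OC2(OC)c3ccccc3)C=CC=C[C@H]1O2 | intermediate
7 | benzoyl chloride | O=C(Cl)c1ccccc1 | starting material
8 | [(3aR,7aR)-2-methoxy-2-phenyl-3a,7a-dihydro-1,3-benzodioxol-3a-yl]methyl benzoate | O=C(OC[C@]1(OC2(OC)c3ccccc3)C=CC=C[C@H]1O2)c1ccccc1 | intermediate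
9 | 2,5-epidioxide of 8, peroxide bridge C2–O–O–C5 anti to the dioxolane (C1 R, C2 R, C5 S, C6 R) | O=C(OC[C@]1(OC2(OC)c3ccccc3)[C@@H]4OO[C@@H](C=C4)[C@H]1O2)c1ccccc1 | intermediate
10 | [(1R,2R,5S,6R)-6-benzoyloxy-1-hydroxy-2,5-epidioxycyclohex-3-en-1-yl]methyl benzoate | O=C(OC[C@]1(O)[C@@H]2OO[C@@H](C=C2)[C@H]1OC(=O)c1ccccc1)c1ccccc1 | intermediate
11 | [(1S,2R,5S,6R)-6-benzoyloxy-1,2,5-trihydroxycyclohex-3-en-1-yl]methyl benzoate | O=C(OC[C@]1(O)[C@H](O)C=C[C@H](O)[C@H]1OC(=O)c1ccccc1)c1ccccc1 | intermediate
12 | [(1S,2S,5S,6R)-6-benzoyloxy-1,2-epoxy-5-hydroxycyclohex-3-en-1-yl]methyl benzoate | O=C(OC[C@]12O[C@H]1C=C[C@H](O)[C@H]2OC(=O)c1ccccc1)c1ccccc1 | intermediate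
13 | [(1R,2R,5S,6R)-6-benzoyloxy-2-chloro-1,5-dihydroxycyclohex-3-en-1-yl]methyl benzoate | O=C(OC[C@]1(O)[C@H](Cl)C=C[C@H](O)[C@H]1OC(=O)c1ccccc1)c1ccccc1 | target

**Step count and risks**
Total steps: 10. Longest linear sequence: 10 steps (1 to 13); 4 and 7 are purchased.

Steps most likely to fail:

1. Step 9 — loss of chemoselectivity in the dehydrative closure: the O5 hydroxyl may be activated instead of O2, followed by participation of the neighbouring O6 benzoate or by elimination. Fallback: setting out from 11, the less hindered O5 hydroxyl would be silylated (t-BuMe2SiCl, imidazole, DMF, 0 °C) to the 5-O-tert-butyldimethylsilyl ether of 11, F1. The secondary O2 hydroxyl would then be sulfonylated (MsCl, Et3N, CH2Cl2, −20 °C) to the 2-O-methanesulfonate of F1, F2. The oxirane would be closed by base (KN(SiMe3)2, THF, −78 °C) through rear-side displacement of the mesylate by the O1 alkoxide, giving the 5-O-silyl ether of oxirane 12, F3. Chloride opening as in step 10 would give the 5-O-silyl ether of 13, F4, and HF·pyridine (THF, 0 °C) would bring the route back at 13.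

2. Step 7 — hemiorthoester collapse in the wrong direction (benzoate left on the tertiary O1) or acid-induced breakdown of the peroxide. Fallback: setting out from 9, the peroxide would be reduced first with thiourea (MeOH, rt), which the orthoester survives, to the 2,5-diol orthoester F5. Both hydroxyls would be capped (Et3SiCl, imidazole, DMAP, DMF) as the 2,5-bis-O-triethylsilyl orthoester F6. The orthoester would then be hydrolysed (PPTS, wet acetone, 0 °C). With no peroxide and no free neighbouring hydroxyl left, the product can be equilibrated with Et3N/DMAP to the secondary benzoate, the 2,5-bis-O-triethylsilyl ether of 11, F7. HF·pyridine would then return the route at 11.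

3. Step 10 — competing SN2' attack at C4, front-side ion-pair collapse or benzoate participation under protic acid. Fallback: setting out from 12, the O5 hydroxyl would be silylated (Et3SiCl, imidazole, DMF) to the 5-O-triethylsilyl ether of 12, F8. The oxirane would then be opened without protic acid by phosphine-catalysed insertion of a silyl chloride (Me3SiCl, Ph3P cat., CH2Cl2, −20 °C), in which chloride attacks C2 of the silylated oxirane from the rear, to give the 1-O-trimethylsilyl-5-O-triethylsilyl ether of 13, F9. HF·pyridine would remove both silyl groups and rejoin the route at 13.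

**Further compounds**
F1 | step 9 | 5-O-tert-butyldimethylsilyl ether of 11 | O=C(OC[C@]1(O)[C@H](O)C=C[C@H](O[Si](C)(C)C(C)(C)C)[C@H]1OC(=O)c1ccccc1)c1ccccc1
F2 | step 9 | 2-O-methanesulfonate of F1 | O=C(OC[C@]1(O)[C@H](OS(C)(=O)=O)C=C[C@H](O[Si](C)(C)C(C)(C)C)[C@H]1OC(=O)c1ccccc1)c1ccccc1
F3 | step 9 | 5-O-tert-butyldimethylsilyl ether of oxirane 12 | O=C(OC[C@]12O[C@H]1C=C[C@H](O[Si](C)(C)C(C)(C)C)[C@H]2OC(=O)c1ccccc1)c1ccccc1
F4 | step 9 | 5-O-tert-butyldimethylsilyl ether of 13 | O=C(OC[C@]1(O)[C@H](Cl)C=C[C@H](O[Si](C)(C)C(C)(C)C)[C@H]1OC(=O)c1ccccc1)c1ccccc1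
F5 | step 7 | 2,5-diol orthoester (peroxide of 9 reduced, O2 and O5 anti to the dioxolane) | O=C(OC[C@]1(OC2(OC)c3ccccc3)[C@H](O)C=C[C@H](O)[C@H]1O2)c1ccccc1
F6 | step 7 | 2,5-bis-O-triethylsilyl ether of F5 | O=C(OC[C@]1(OC2(OC)c3ccccc3)[C@H](O[Si](CC)(CC)CC)C=C[C@H](O[Si](CC)(CC)CC)[C@H]1O2)c1ccccc1
F7 | step 7 | 2,5-bis-O-triethylsilyl ether of 11 | O=C(OC[C@]1(O)[C@H](O[Si](CC)(CC)CC)C=C[C@H](O[Si](CC)(CC)CC)[C@H]1OC(=O)c1ccccc1)c1ccccc1
F8 | step 10 | 5-O-triethylsilyl ether of oxirane 12 | O=C(OC[C@]12O[C@H]1C=C[C@H](O[Si](CC)(CC)CC)[C@H]2OC(=O)c1ccccc1)c1ccccc1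
F9 | step 10 | 1-O-trimethylsilyl-5-O-triethylsilyl ether of 13 | O=C(OC[C@]1(O[Si](C)(C)C)[C@H](Cl)C=C[C@H](O[Si](CC)(CC)CC)[C@H]1OC(=O)c1ccccc1)c1ccccc1
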